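**Retrosynthetic overview**
1. Target: all-E (6R)-7′,8′-dihydro-ε,ψ-carotene (carotenoid numbering: ring C1–C6, chain C7–C15, then C15′→C1′ along the acyclic half). The last step makes the C14′–C15′ single bond from a C21 ring-half (E)-alkenyl iodide (iodine on C15′) and a C18 terminal dienyne (C13′≡C14′–H); the C13′ methyl comes from Me3Al in the same pot.
2. Enabling feature: the C13′(CH3)=C14′H unit, a methyl-branched trisubstituted alkene whose CH carbon (C14′) carries the bond to C15′. This 2-methylalk-1-enyl terminus is exactly what syn methyl-metalation of a terminal alkyne delivers, so the branch, the 13′E geometry and the nucleophilic carbon for the sp2–sp2 coupling arise together. The isolated C1′=C2′ and C5′=C6′ alkenes and the ring C4=C5 alkene are inert.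
3. Ring half: (R)-α-ionone → HWE (C2 nitrile) → DIBAL → HWE (C5 nitrile) → DIBAL → (R)-α-retinal → Takai iodo-olefination.
4. Acyclic half: (2E,6E)-farnesol → farnesal → Takai dienyl iodide → Pd/Zn ethynylation.
5. Rings: none is formed in the route; the only ring (the cyclohexene ε-ring, C1–C6) and its single stereocentre C6 are carried intact from (R)-α-ionone.

Key step: step 9

Assumption: (R)-(+)-α-ionone of high ee is taken as a purchasable chiral-pool ketone; it supplies the only stereocentre (C6, R), which sits on an sp3 carbon that no later step touches.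

**Step 1**
Reactants: 1 (R)-α-ionone, (3E)-4-[(1R)-2,6,6-trimethylcyclohex-2-en-1-yl]but-3-en-2-one
Product: 2 (2E,4E)-3-methyl-5-[(1R)-2,6,6-trimethylcyclohex-2-en-1-yl]penta-2,4-dienenitrile
Conditions: (EtO)2P(O)CH2CN, NaH, THF, 0 °C → rt; chromatography to remove the 2Z isomer
Reagents that add atoms: diethyl (cyanomethyl)phosphonate, CCOP(=O)(CC#N)OCC
Why: Horner–Wadsworth–Emmons olefination of the methyl ketone with the cyano-stabilised phosphonate anion should give mainly the E trisubstituted alkene, and this weakly basic anion should not remove the vinylogous C–H at the ring stereocentre, so the (R) configuration is carried through.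

**Step 2**
Reactants: 2 (2E,4E)-3-methyl-5-[(1R)-2,6,6-trimethylcyclohex-2-en-1-yl]penta-2,4-dienenitrile
Product: 4 (2E,4E)-3-methyl-5-[(1R)-2,6,6-trimethylcyclohex-2-en-1-yl]penta-2,4-dienal, via C15 N-diisobutylalumanyl aldimine 3 (not isolated)
Conditions: DIBAL-H (1.2 equiv), toluene, −78 °C; then wet SiO2 or aq. Rochelle salt, 0 °C
Reagents that add atoms: water, O
Why: Partial nitrile reduction with DIBAL-H should stop at the N-aluminio aldimine 3, which is hydrolysed on work-up to the dienal (oxygen from water) without touching the diene geometry or the ring alkene.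

**Step 3**
Reactants: 4 (2E,4E)-3-methyl-5-[(1R)-2,6,6-trimethylcyclohex-2-en-1-yl]penta-2,4-dienal
Product: 5 (R)-α-retinonitrile, (2E,4E,6E,8E)-3,7-dimethyl-9-[(1R)-2,6,6-trimethylcyclohex-2-en-1-yl]nona-2,4,6,8-tetraenenitrile
Conditions: (EtO)2P(O)CH2C(CH3)=CHCN (E/Z mixture as sold), NaH, THF, 0 °C; then 4, 0 °C → rt, dark; chromatography to remove the 2Z (13-cis) isomer
Reagents that add atoms: diethyl (3-cyano-2-methylprop-2-en-1-yl)phosphonate, CCOP(=O)(CC(C)=CC#N)OCC
Why: Vinylogous Horner–Wadsworth–Emmons olefination with the allylic cyano-phosphonate anion should form the new disubstituted alkene with E geometry and add five carbons at once, the 13-cis isomer from equilibration of the allylic anion being expected as the minor, separable component.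

**Step 4**
Reactants: 5 (R)-α-retinonitrile
Product: 7 (R)-α-retinal, (2E,4E,6E,8E)-3,7-dimethyl-9-[(1R)-2,6,6-trimethylcyclohex-2-en-1-yl]nona-2,4,6,8-tetraenal, via C20 N-diisobutylalumanyl aldimine 6 (not isolated)
Conditions: DIBAL-H (1.2 equiv), toluene, −78 °C; then wet SiO2, 0 °C; dark
Reagents that add atoms: water, O
Why: The same partial nitrile reduction as in step 2 should give the tetraenal after hydrolysis of aldimine 6, the low temperature and non-acidic work-up keeping the chain all-E and the doubly allylic ring stereocentre intact.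

**Step 5**
Reactants: 7 (R)-α-retinal
Product: 8 (6R)-6-[(1E,3E,5E,7E,9E)-10-iodo-3,7-dimethyldeca-1,3,5,7,9-pentaen-1-yl]-1,5,5-trimethylcyclohex-1-ene
Conditions: CHI3 (2 equiv), CrCl2 (6 equiv), THF–dioxane, 0 °C → rt, dark, trace BHT; used at once
Reagents that add atoms: iodoform, IC(I)I
Why: Takai iodo-olefination, in which the gem-dichromium carbenoid from CHI3 and CrCl2 adds to the aldehyde and the β-oxido organochromium eliminates from its less crowded conformer, should give the (E)-alkenyl iodide under non-basic conditions that are chemoselective for the aldehyde.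

**Step 6**
Reactants: 9 (2E,6E)-farnesol, (2E,6E)-3,7,11-trimethyldodeca-2,6,10-trien-1-ol
Product: 10 (2E,6E)-farnesal, (2E,6E)-3,7,11-trimethyldodeca-2,6,10-trienal
Conditions: activated MnO2 (excess), hexane, rt
Reagents that add atoms: none
Why: MnO2 should oxidise the allylic primary alcohol selectively to the enal without over-oxidation and with retention of the 2E geometry, the isolated alkenes being inert.

**Step 7**
Reactants: 10 (2E,6E)-farnesal
Product: 11 (1E,3E,7E)-1-iodo-4,8,12-trimethyltrideca-1,3,7,11-tetraene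
Conditions: CHI3 (2 equiv), CrCl2 (6 equiv), THF–dioxane, 0 °C → rt, dark
Reagents that add atoms: iodoform, IC(I)I
Why: Takai iodo-olefination as in step 5 should convert the enal into the (1E,3E)-dienyl iodide with the new alkene E, without isomerising the existing trisubstituted alkenes.

**Step 8**
Reactants: 11 (1E,3E,7E)-1-iodo-4,8,12-trimethyltrideca-1,3,7,11-tetraene
Product: 12 (3E,5E,9E)-6,10,14-trimethylpentadeca-3,5,9,13-tetraen-1-yne
Conditions: HC≡CMgBr (3 equiv), ZnBr2 (3 equiv), THF, 0 °C; then 11, Pd(PPh3)4 (5 mol %), rt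
Reagents that add atoms: ethynylmagnesium bromide, C#C[Mg]Br
Why: Negishi alkynylation (oxidative addition of Pd(0) into the alkenyl C–I bond, transmetalation from ethynylzinc bromide, reductive elimination) should give the terminal dienyne with retention of both alkene geometries and without the diyne by-products of copper-based ethynylation.

**Step 9**
Reactants: 12 (3E,5E,9E)-6,10,14-trimethylpentadeca-3,5,9,13-tetraen-1-yne and 8 (6R)-6-[(1E,3E,5E,7E,9E)-10-iodo-3,7-dimethyldeca-1,3,5,7,9-pentaen-1-yl]-1,5,5-trimethylcyclohex-1-ene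
Product: 15 all-E (6R)-7′,8′-dihydro-ε,ψ-carotene (target), via alkenyldimethylalane 13 (not isolated), via alkenylzinc chloride 14 (not isolated)
Conditions: 12 (1.3 equiv), Me3Al (2 equiv), Cp2ZrCl2 (25 mol %), CH2Cl2, rt; evaporate volatiles; ZnCl2 (1.3 equiv), THF; then 8, Pd2(dba)3 (2.5 mol %), P(2-furyl)3 (10 mol %), THF–DMF, rt, dark, Ar; chromatography on deactivated alumina, crystallisation
Reagents that add atoms: trimethylaluminium, C[Al](C)C
Why: Cp2ZrCl2/Me3Al forms a methylzirconocene–aluminate that adds methyl and metal syn across the terminal C≡C of 12, methyl to the internal carbon (C13′) and metal to the terminal CH (C14′), giving the (E)-2-methylalkenylalane 13; after removal of excess Me3Al, Al→Zn exchange gives 14, Pd(0) inserts into the C–I bond of 8, and transmetalation/reductive elimination form the C14′–C15′ bond with retention at both alkenes. The closest known reaction type is this same one-pot Zr-catalysed methylalumination/Pd–Zn (Negishi) alkenyl–alkenyl coupling of conjugated terminal enynes with alkenyl halides, an established way to build methyl-branched all-E polyenes. No ring is closed and no stereocentre is formed; the step installs the C13′ methyl branch, sets the 13′E geometry, makes the central single bond and so completes the C40 skeleton and the conjugated octaene in the last operation. The selectivities needed are regio- and syn-selective carbometalation, secured by the terminal alkyne (metal to the unhindered CH); chemoselectivity, secured because the isolated trisubstituted alkenes and the conjugated diene do not undergo methylalumination under these conditions; and alkenyl rather than methyl transfer to palladium, secured by evaporating excess Me3Al and by the faster transmetalation of sp2 groups. The 15E geometry is carried in from 8, and the (6R) centre, remote and without an acidifying group, is not touched.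

**Compound list**
1 | (R)-α-ionone, (3E)-4-[(1R)-2,6,6-trimethylcyclohex-2-en-1-yl]but-3-en-2-one | CC(=O)/C=C/[C@H]1C(C)=CCCC1(C)C | starting material
2 | (2E,4E)-3-methyl-5-[(1R)-2,6,6-trimethylcyclohex-2-en-1-yl]penta-2,4-dienenitrile | N#C/C=C(C)/C=C/[C@H]1C(C)=CCCC1(C)C | intermediate
3 | N-(diisobutylalumanyl) aldimine of 4 | CC(C)C[Al](CC(C)C)N=C/C=C(C)/C=C/[C@H]1C(C)=CCCC1(C)C | intermediate (not isolated)
4 | (2E,4E)-3-methyl-5-[(1R)-2,6,6-trimethylcyclohex-2-en-1-yl]penta-2,4-dienal | O=C/C=C(C)/C=C/[C@H]1C(C)=CCCC1(C)C | intermediate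
5 | (R)-α-retinonitrile, (2E,4E,6E,8E)-3,7-dimethyl-9-[(1R)-2,6,6-trimethylcyclohex-2-en-1-yl]nona-2,4,6,8-tetraenenitrile | N#C/C=C(C)/C=C/C=C(C)/C=C/[C@H]1C(C)=CCCC1(C)C | intermediate
6 | N-(diisobutylalumanyl) aldimine of 7 | CC(C)C[Al](CC(C)C)N=C/C=C(C)/C=C/C=C(C)/C=C/[C@H]1C(C)=CCCC1(C)C | intermediate (not isolated)
7 | (R)-α-retinal, (2E,4E,6E,8E)-3,7-dimethyl-9-[(1R)-2,6,6-trimethylcyclohex-2-en-1-yl]nona-2,4,6,8-tetraenal | O=C/C=C(C)/C=C/C=C(C)/C=C/[C@H]1C(C)=CCCC1(C)C | intermediate
8 | (6R)-6-[(1E,3E,5E,7E,9E)-10-iodo-3,7-dimethyldeca-1,3,5,7,9-pentaen-1-yl]-1,5,5-trimethylcyclohex-1-ene | I/C=C/C=C(C)/C=C/C=C(C)/C=C/[C@H]1C(C)=CCCC1(C)C | intermediate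
9 | (2E,6E)-farnesol, (2E,6E)-3,7,11-trimethyldodeca-2,6,10-trien-1-ol | CC(C)=CCC/C(C)=C/CC/C(C)=C/CO | starting material
10 | (2E,6E)-farnesal, (2E,6E)-3,7,11-trimethyldodeca-2,6,10-trienal | CC(C)=CCC/C(C)=C/CC/C(C)=C/C=O | intermediate
11 | (1E,3E,7E)-1-iodo-4,8,12-trimethyltrideca-1,3,7,11-tetraene | CC(C)=CCC/C(C)=C/CC/C(C)=C/C=C/I | intermediate
12 | (3E,5E,9E)-6,10,14-trimethylpentadeca-3,5,9,13-tetraen-1-yne | CC(C)=CCC/C(C)=C/CC/C(C)=C/C=C/C#C | intermediate
13 | dimethyl[(1E,3E,5E,9E)-2,6,10,14-tetramethylpentadeca-1,3,5,9,13-pentaen-1-yl]alumane | CC(C)=CCC/C(C)=C/CC/C(C)=C/C=C/C(C)=C/[Al](C)C | intermediate (not isolated)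
14 | chloro[(1E,3E,5E,9E)-2,6,10,14-tetramethylpentadeca-1,3,5,9,13-pentaen-1-yl]zinc | CC(C)=CCC/C(C)=C/CC/C(C)=C/C=C/C(C)=C/[Zn]Cl | intermediate (not isolated)
15 | all-E (6R)-7′,8′-dihydro-ε,ψ-carotene | CC(C)=CCC/C(C)=C/CC/C(C)=C/C=C/C(C)=C/C=C/C=C(C)/C=C/C=C(C)/C=C/[C@H]1C(C)=CCCC1(C)C | target

**Step count and risks**
Total steps: 9. Longest linear sequence: 6 (steps 1–5, then 9).

Steps most likely to fail:

1. Step 9. What may go wrong: incomplete or regio-unselective carbometalation of the conjugated dienyne, competing transfer of a methyl group to palladium, and Lewis-acid- or light-induced E/Z scrambling of the polyenyl iodide before it couples. Fallback: separate the two events and reverse the polarity, setting out from 12 and 7 and coming back at 15. The same Zr-catalysed methylalumination of 12 is quenched with I2 (THF, −30 °C, dark, thiosulfate work-up) to give isolable (1E,3E,5E,9E)-1-iodo-2,6,10,14-tetramethylpentadeca-1,3,5,9,13-pentaene F1, whose regio- and stereochemistry can be checked before use. Takai–Utimoto boryl-olefination of 7 (CrCl2, LiI, Cl2CHBpin, THF, rt, dark) gives the (E)-pentaenyl pinacol boronate 2-[(1E,3E,5E,7E,9E)-4,8-dimethyl-10-[(1R)-2,6,6-trimethylcyclohex-2-en-1-yl]deca-1,3,5,7,9-pentaen-1-yl]-4,4,5,5-tetramethyl-1,3,2-dioxaborolane F2. Suzuki–Miyaura coupling of F1 and F2 (Pd(PPh3)4, aq. KOH, THF, rt, dark) should then give 15.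

2. Step 5. What may go wrong: single-electron reduction and pinacol-type dimerisation of the extended polyenal by Cr(II), erosion of E selectivity at the new alkene, and decomposition of the tetraenyl iodide (light, traces of acid) during isolation. Fallback: a chromium-free route, setting out from 7 and coming back at 8. Colvin homologation of 7 with lithiated trimethylsilyldiazomethane (TMSCHN2, n-BuLi, THF, −78 °C → rt) should give the terminal alkyne (6R)-6-[(1E,3E,5E,7E)-3,7-dimethyldeca-1,3,5,7-tetraen-9-yn-1-yl]-1,5,5-trimethylcyclohex-1-ene F3. Hydrozirconation with Cp2Zr(H)Cl (THF, rt, dark) should add syn and terminally to give the (E)-alkenylzirconocene chloride F4 (not isolated), and iodinolysis (I2, THF, −78 °C) should give 8 with retention.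

3. Step 3. What may go wrong: poor control of the C13=C14 geometry through equilibration of the allylic phosphonate anion, giving isomer mixtures that are hard to separate at the nitrile stage, and base-mediated self-condensation of the dienal. Fallback: a different C5 building block at the ester oxidation level, setting out from 4 and coming back at 7. Horner–Wadsworth–Emmons reaction of 4 with triethyl 3-methyl-4-phosphonocrotonate (n-BuLi, DMPU, THF, −78 → 0 °C) should give ethyl (R)-α-retinoate, ethyl (2E,4E,6E,8E)-3,7-dimethyl-9-[(1R)-2,6,6-trimethylcyclohex-2-en-1-yl]nona-2,4,6,8-tetraenoate F5, with better 13E control and purification by chromatography or crystallisation. DIBAL-H (CH2Cl2, −78 °C) should give (R)-α-retinol, (2E,4E,6E,8E)-3,7-dimethyl-9-[(1R)-2,6,6-trimethylcyclohex-2-en-1-yl]nona-2,4,6,8-tetraen-1-ol F6, and MnO2 (CH2Cl2, rt, dark) should give 7.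

**Further compounds**
F1 | step 9 | (1E,3E,5E,9E)-1-iodo-2,6,10,14-tetramethylpentadeca-1,3,5,9,13-pentaene | CC(C)=CCC/C(C)=C/CC/C(C)=C/C=C/C(C)=C/I
F2 | step 9 | 2-[(1E,3E,5E,7E,9E)-4,8-dimethyl-10-[(1R)-2,6,6-trimethylcyclohex-2-en-1-yl]deca-1,3,5,7,9-pentaen-1-yl]-4,4,5,5-tetramethyl-1,3,2-dioxaborolane | CC1(C)OB(/C=C/C=C(C)/C=C/C=C(C)/C=C/[C@H]2C(C)=CCCC2(C)C)OC1(C)C
F3 | step 5 | (6R)-6-[(1E,3E,5E,7E)-3,7-dimethyldeca-1,3,5,7-tetraen-9-yn-1-yl]-1,5,5-trimethylcyclohex-1-ene | C#C/C=C(C)/C=C/C=C(C)/C=C/[C@H]1C(C)=CCCC1(C)C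
F4 | step 5 | chlorobis(cyclopentadienyl)[(1E,3E,5E,7E,9E)-4,8-dimethyl-10-[(1R)-2,6,6-trimethylcyclohex-2-en-1-yl]deca-1,3,5,7,9-pentaen-1-yl]zirconium (not isolated; Cp rings written σ-bonded in the SMILES) | Cl[Zr](/C=C/C=C(C)/C=C/C=C(C)/C=C/[C@H]1C(C)=CCCC1(C)C)(C1C=CC=C1)C1C=CC=C1
F5 | step 3 | ethyl (2E,4E,6E,8E)-3,7-dimethyl-9-[(1R)-2,6,6-trimethylcyclohex-2-en-1-yl]nona-2,4,6,8-tetraenoate | CCOC(=O)/C=C(C)/C=C/C=C(C)/C=C/[C@H]1C(C)=CCCC1(C)C
F6 | step 3 | (2E,4E,6E,8E)-3,7-dimethyl-9-[(1R)-2,6,6-trimethylcyclohex-2-en-1-yl]nona-2,4,6,8-tetraen-1-ol | OC/C=C(C)/C=C/C=C(C)/C=C/[C@H]1C(C)=CCCC1(C)C
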